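The readings were computed for substances that don't exist; the scatter is artificial.

Should the next run charge 20 mM of starting material on 30.0 mM of partner, or should the starting material change?

| flask | starting material | partner | remark | time |
|---|---|---|---|---|
| Thursday's | 10 mM | 30 mM | run made earlier |  |
| Friday's | 15 mM | 30 mM | run made earlier |  |
| flask | 20 mM | 30.0 mM |  | 40 min |

| run | time / min | bis adduct / % | tris adduct / % |
|---|---|---|---|
| Thursday's | 6.00 | 28 | 1 |
| Thursday's | 12.0 | 31 | 6 |
| Thursday's | 15.0 | 33 | 4 |
| Thursday's | 25.0 | 36 | 4 |
| Thursday's | 30.0 | 34 | 5 |
| Thursday's | 40.0 | 36 | 2 |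
| Friday's | 3.00 | 18 | 2 |
| Friday's | 5.00 | 21 | 2 |
| Friday's | 8.00 | 23 | 5 |
| Friday's | 12.0 | 27 | 5 |
| Friday's | 15.0 | 29 | 2 |
| Friday's | 25.0 | 28 | 6 |
| Friday's | 40.0 | 27 | 6 |

(readings scatter by 1.5 percentage points)



1. concentration of bis adduct at 40 min, in mM
2. concentration of tris adduct at 40 min, in mM

Thursday's bis adduct levels off near 35.3% of the starting material charged (mean from 25.0 min on), and Friday's near 28.0% (mean from 15.0 min on). The runs differ in loading e, the equivalents of partner per starting material: 3.00 against 2.00.

Here is my own reckoning. Bis adduct puts two partners on one molecule, so I let its share rise as e·e at low loading and bend towards a ceiling S: share = S·e·e/(e·e + E·E). The two plateaus, as readings, give S = 44.7% and E = 1.54, the half-loading, the loading at which the share reaches half the ceiling.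

Your flask has loading 1.50, close to E, so the rule gives it an estimated share of 21.7%, and an estimated c(bis adduct) of 4.34 mM. With partner held, this rule tops out where e equals E, at 19.4 mM of starting material, so I would charge 20 mM as planned.

The forecast gives more bis adduct than I do: 5.1 mM, with 0.72 mM of tris adduct. Its ground is “this looks like reversible equilibrium rather than a slow reaction”.

The flask gives 4.50 mM of bis adduct and 0.501 mM of tris adduct.

    starting material + partner → first product (k = 0.459 /M/s)
    partner + first product → bis adduct (k = 0.179 /M/s)
    partner + bis adduct → tris adduct (k = 0.171 /M/s)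
    partner + tris adduct → tetra adduct (k = 1.16 /M/s)
    2 partner → self-condensation product (k = 0.0550 /M/s)

In the flask partner, the limiting reagent, stands at 0% of its charge at 40 min, with 17% of the starting material still unbound. The flask has come to rest: at 400 min it still holds 4.50 mM of bis adduct and 0.501 mM of tris adduct. Its bis adduct share of 22.5% stands beside the 21.7% reckoned from E.

The neighbour with 12 mM of partner has loading 0.600, below E, so the half-loading gives a share of 5.86%, or 1.17 mM of bis adduct. That flask gives 1.17 mM.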